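## Retrosynthetic overview
1. Target 11 comes from its 2'-O-acetate 10; the acetate is removed last.
2. Ring C of 10 is cut at C3–C4 and O1–C2, giving salicylaldehyde 3 and aryl enol ether 7. Both bonds form at the achiral isoflavylium level. C3 is then set by a chiral Brønsted acid/Hantzsch ester cascade transfer hydrogenation that leaves the prenyl and chromene C=C untouched.
3. 7 comes from 5 by C1 homologation with the phenol capped in the same flask; 5 comes from 1 + 4 by chromenylation.
4. 3 comes from 1 + 2 by nuclear prenylation, so both halves derive from the same aldehyde 1.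
5. Ring order: the dimethylpyran on ring B (step 2), then the central dihydropyran ring C (step 4).

Assumption: no precedent fixes the sense of induction of the new step. The catalyst enantiomer is chosen to deliver the 3R series, as judged from the first run; both enantiomers are equally available.

## Route

**Step 1**
Reactants: 1 2,4-dihydroxybenzaldehyde; 2 prenyl bromide (1-bromo-3-methylbut-2-ene)
Product: 3 2,4-dihydroxy-3-(3-methylbut-2-en-1-yl)benzaldehyde
Conditions: KOH (1.1 equiv), H2O, 0 °C → rt, 16 h; chromatography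
Reagents that add atoms: none
Why: This is a phenolate C-alkylation (nuclear prenylation): in water the phenolate oxygens are shielded by hydrogen bonding, so the doubly activated C3 between them attacks the soft allylic bromide, a known but moderate-yielding reaction (about 30–40 %, with O-prenyl and 5-prenyl isomers separated).

**Step 2**
Reactants: 1 2,4-dihydroxybenzaldehyde; 4 3-methylbut-2-enal (prenal)
Product: 5 5-hydroxy-2,2-dimethyl-2H-chromene-6-carbaldehyde
Conditions: ethylenediammonium diacetate (20 mol %), toluene, reflux (Dean–Stark), 8 h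
Reagents that add atoms: none
Why: This is a Knoevenagel-type condensation followed by oxa-6π electrocyclisation (formal [3+3] chromenylation): C3 adds to the prenal iminium ion, water is lost to give the o-quinone methide, and the ring closes on the free 4-OH because the 2-OH is chelated to the CHO, which gives the angular chromene.

**Step 3**
Reactants: 5 5-hydroxy-2,2-dimethyl-2H-chromene-6-carbaldehyde
Product: 7 6-(2-methoxyethenyl)-2,2-dimethyl-2H-chromen-5-yl acetate (E/Z mixture), via potassium 6-(2-methoxyethenyl)-2,2-dimethyl-2H-chromen-5-olate 6 (not isolated)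
Conditions: MeOCH2PPh3Cl (2.0 equiv), KOtBu (3.0 equiv), THF, 0 °C → rt; then Ac2O (3 equiv), 0 °C; Et3N-washed silica
Reagents that add atoms: (methoxymethyl)triphenylphosphonium chloride COC[P+](c1ccccc1)(c1ccccc1)c1ccccc1.[Cl-]; acetic anhydride CC(=O)OC(C)=O
Why: Wittig methoxymethylenation works on the salicylaldehyde phenoxide when extra base is used, and in-flask O-acetylation caps the ortho phenol, which would otherwise close onto the enol ether to a benzofuran as soon as acid is present.

**Step 4 (key step)**
Reactants: 3 2,4-dihydroxy-3-(3-methylbut-2-en-1-yl)benzaldehyde (1.1 equiv); 7 6-(2-methoxyethenyl)-2,2-dimethyl-2H-chromen-5-yl acetate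
Product: 10 6-[(3R)-7-hydroxy-8-(3-methylbut-2-en-1-yl)-3,4-dihydro-2H-chromen-3-yl]-2,2-dimethyl-2H-chromen-5-yl acetate, via 6-[7-hydroxy-2-methoxy-8-(3-methylbut-2-en-1-yl)-2H-chromen-3-yl]-2,2-dimethyl-2H-chromen-5-yl acetate 8 (not isolated), via 6-[7-hydroxy-8-(3-methylbut-2-en-1-yl)-4H-chromen-3-yl]-2,2-dimethyl-2H-chromen-5-yl acetate 9 (not isolated)
Conditions: (i) 3,3'-bis(2,4,6-triisopropylphenyl)-BINOL N-triflylphosphoramide (10 mol %; the enantiomer that gives (3R)-10), 3 Å MS, PhMe–CH2Cl2, rt, slow addition of 7; (ii) diethyl Hantzsch ester (2.5 equiv), −20 → 0 °C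
Reagents that add atoms: none
Why: Proposed new method: one chiral Brønsted acid first runs an isoflavylium-forming condensation and then an oxa-analogue of the quinoline cascade transfer hydrogenation; in (i) the acid-activated salicylaldehyde 3 is attacked by the nucleophilic aryl-bearing carbon of enol ether 7 (C3–C4 bond), the 2-OH closes on the oxocarbenium ion (O1–C2 bond), and the C4 oxygen leaves through the 7-OH-stabilised quinone methide to give 8, a neutral reservoir (labile acetal carbon, erased on ionisation) of the achiral isoflavylium/chiral-anion pair, acid condensation of salicylaldehydes with arylacetaldehyde equivalents being the known entry to isoflavylium salts; in (ii) the Hantzsch ester, hydrogen-bonded to the anion, delivers hydride to C4 (soft 1,4-mode) to give the achiral enol ether 9, the confined acid protonates C3 on its Si face (the step that sets 3R), and the oxocarbenium ion pair is trapped at C2 by a second hydride; the 2'-OAc group lowers the donor power of ring B so that protonation follows enol-ether polarity and it blocks benzofuran or pterocarpan closure, any 2H-chromene isomer re-enters by hydride exchange with the pyrylium ion or by C3 protonation to the 7-OH para-quinone methide, and the prenyl and chromene C=C are not basic enough to react; the closest known reaction types are the chiral phosphoric acid/Hantzsch ester cascade reduction of 3-substituted quinolines (stereocentre set by protonation), the chiral-phosphate-paired 1,4-reduction of 1-benzopyrylium ions, and the N-triflylphosphoramide-catalysed enantioselective protonation of 2-aryl cyclic silyl enol ethers.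

**Step 5**
Reactants: 10 6-[(3R)-7-hydroxy-8-(3-methylbut-2-en-1-yl)-3,4-dihydro-2H-chromen-3-yl]-2,2-dimethyl-2H-chromen-5-yl acetate
Product: 11 6-[(3R)-7-hydroxy-8-(3-methylbut-2-en-1-yl)-3,4-dihydro-2H-chromen-3-yl]-2,2-dimethyl-2H-chromen-5-ol (target)
Conditions: K2CO3 (0.2 equiv), MeOH, Ar, 0 °C → rt
Reagents that add atoms: none
Why: Base-catalysed transesterification (Zemplén type) cleaves the activated aryl acetate, and since C3–H is not acidic and both alkenes are inert to mild base, the 3R centre is kept.

## Compound list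
1 | 2,4-dihydroxybenzaldehyde | O=Cc1ccc(O)cc1O | starting material
2 | prenyl bromide | CC(C)=CCBr | starting material
3 | 2,4-dihydroxy-3-(3-methylbut-2-en-1-yl)benzaldehyde | CC(C)=CCc1c(O)ccc(C=O)c1O | intermediate
4 | 3-methylbut-2-enal | CC(C)=CC=O | starting material
5 | 5-hydroxy-2,2-dimethyl-2H-chromene-6-carbaldehyde | CC1(C)C=Cc2c(O1)ccc(C=O)c2O | intermediate
6 | potassium 6-(2-methoxyethenyl)-2,2-dimethyl-2H-chromen-5-olate (E/Z, not isolated) | [K+].COC=Cc1ccc2OC(C)(C)C=Cc2c1[O-] | intermediate
7 | 6-(2-methoxyethenyl)-2,2-dimethyl-2H-chromen-5-yl acetate (E/Z) | COC=Cc1ccc2OC(C)(C)C=Cc2c1OC(C)=O | intermediate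
8 | 2-methoxyisoflav-3-ene: 6-[7-hydroxy-2-methoxy-8-prenyl-2H-chromen-3-yl]-2,2-dimethyl-2H-chromen-5-yl acetate (labile acetal, not isolated) | CC(C)=CCc1c(O)ccc2c1OC(OC)C(=C2)c1ccc3c(c1OC(C)=O)C=CC(C)(C)O3 | intermediate
9 | isoflav-2-ene: 6-[7-hydroxy-8-prenyl-4H-chromen-3-yl]-2,2-dimethyl-2H-chromen-5-yl acetate (achiral, not isolated) | CC(C)=CCc1c(O)ccc2c1OC=C(C2)c1ccc3c(c1OC(C)=O)C=CC(C)(C)O3 | intermediate
10 | 6-[(3R)-7-hydroxy-8-prenyl-3,4-dihydro-2H-chromen-3-yl]-2,2-dimethyl-2H-chromen-5-yl acetate | CC(C)=CCc1c(O)ccc2c1OC[C@@H](c1ccc3c(c1OC(C)=O)C=CC(C)(C)O3)C2 | intermediate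
11 | 6-[(3R)-7-hydroxy-8-prenyl-3,4-dihydro-2H-chromen-3-yl]-2,2-dimethyl-2H-chromen-5-ol | CC(C)=CCc1c(O)ccc2c1OC[C@@H](c1ccc3c(c1O)C=CC(C)(C)O3)C2 | target

## Count and risks
Total steps: 5. Longest linear sequence: 4 (steps 2, 3, 4, 5).

**Step 4 (the proposed new step).**
- Risks:
  - 7 may oligomerise before it meets 3.
  - The reduction may stall at the chromene stage.
  - The ee may erode if ring B steers protonation to C2 (C3 cation route), or if the Hantzsch pyridine levels the acid.
- Fallback (known chemistry): it sets out from 7 and 3 and comes back at 10. Enol ether 7 is hydrolysed (PPTS, wet acetone, rt) to (5-acetoxy-2,2-dimethyl-2H-chromen-6-yl)acetaldehyde F1. Aldehyde 3 is reduced (NaBH4, EtOH, 0 °C) to 4-(hydroxymethyl)-2-(3-methylbut-2-en-1-yl)benzene-1,3-diol F2, which loses water under mild acid to its o-quinone methide. The two are joined by the known enamine-catalysed formal [4+2] of aldehydes with o-quinone methides, using (R)-α,α-diphenylprolinol trimethylsilyl ether (20 mol %) and PhCO2H in CHCl3. The C–C bond forms on the unshielded enamine face, which sets 3R. The liberated phenol locks the labile α-aryl aldehyde as the lactol 6-[(3R)-2,7-dihydroxy-8-(3-methylbut-2-en-1-yl)-3,4-dihydro-2H-chromen-3-yl]-2,2-dimethyl-2H-chromen-5-yl acetate F3. Ionic reduction of the lactol (Et3SiH, BF3·OEt2, CH2Cl2, −78 °C) gives 10.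

**Step 1.**
- Risks: low yield and isomer separation, from competing O-alkylation, 5-prenylation and diprenylation.
- Fallback: it sets out from 1 and comes back at 3, replacing direct C-alkylation by O-alkylation followed by a [3,3] shift. The non-chelated 4-OH of 1 is alkylated with 3-chloro-3-methylbut-1-yne (K2CO3, KI, cat. CuI, acetone, reflux) to 2-hydroxy-4-[(2-methylbut-3-yn-2-yl)oxy]benzaldehyde F4. Lindlar semi-hydrogenation gives 2-hydroxy-4-[(2-methylbut-3-en-2-yl)oxy]benzaldehyde F5. An aromatic Claisen rearrangement (PhNEt2, 130 °C) then delivers the allyl unit inverted, that is as a prenyl group. It goes preferentially to C3 because of the bond fixation imposed by the chelated 2-OH/CHO pair, and this gives 3.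

**Step 3.**
- Risks: sluggish olefination of the deactivated phenoxide aldehyde, incomplete capping, and loss of 7 to benzofuran on acidic silica.
- Fallback: it sets out from 5 and comes back at 7, separating protection from olefination. Compound 5 is silylated (TBSCl, imidazole, DMF) to 5-[(tert-butyldimethylsilyl)oxy]-2,2-dimethyl-2H-chromene-6-carbaldehyde F6. This neutral, more electrophilic aldehyde undergoes the Wittig reaction (MeOCH2PPh3Cl, KHMDS, THF) to tert-butyl{[6-(2-methoxyethenyl)-2,2-dimethyl-2H-chromen-5-yl]oxy}dimethylsilane F7. Fluoride-triggered silyl-to-acetyl exchange (TBAF, Ac2O, THF, 0 °C) then gives 7.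

## Further compounds
F1 | step 4 | (5-acetoxy-2,2-dimethyl-2H-chromen-6-yl)acetaldehyde | CC(=O)Oc1c(CC=O)ccc2OC(C)(C)C=Cc12
F2 | step 4 | 4-(hydroxymethyl)-2-(3-methylbut-2-en-1-yl)benzene-1,3-diol | CC(C)=CCc1c(O)ccc(CO)c1O
F3 | step 4 | 6-[(3R)-2,7-dihydroxy-8-(3-methylbut-2-en-1-yl)-3,4-dihydro-2H-chromen-3-yl]-2,2-dimethyl-2H-chromen-5-yl acetate (anomer mixture) | CC(C)=CCc1c(O)ccc2c1OC(O)[C@@H](c1ccc3c(c1OC(C)=O)C=CC(C)(C)O3)C2
F4 | step 1 | 2-hydroxy-4-[(2-methylbut-3-yn-2-yl)oxy]benzaldehyde | C#CC(C)(C)Oc1ccc(C=O)c(O)c1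
F5 | step 1 | 2-hydroxy-4-[(2-methylbut-3-en-2-yl)oxy]benzaldehyde | C=CC(C)(C)Oc1ccc(C=O)c(O)c1
F6 | step 3 | 5-[(tert-butyldimethylsilyl)oxy]-2,2-dimethyl-2H-chromene-6-carbaldehyde | CC1(C)C=Cc2c(O1)ccc(C=O)c2O[Si](C)(C)C(C)(C)C
F7 | step 3 | tert-butyl{[6-(2-methoxyethenyl)-2,2-dimethyl-2H-chromen-5-yl]oxy}dimethylsilane (E/Z) | COC=Cc1ccc2OC(C)(C)C=Cc2c1O[Si](C)(C)C(C)(C)C
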